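**Retrosynthetic overview**

1. Numbering used throughout: C1 = quaternary oxirane carbon (bears C7H2OBz), C2/C3 = CHOAc, C4/C5 = CHOH, C6 = oxirane CH. O2–O5 alternate faces, so C2–C5 map onto an L-ido chain. Endgame: 24 ⇐ (H2) dibenzyl ether 23 ⇐ (BzCl, then Ac2O) triol 21 ⇐ (DDQ) tris-PMB epoxide 20.
2. Key disconnection: the C1–C6 bond and the C6–O bond of the oxirane are cut together, 20 ⇐ acyclic 1-alkoxy-2-ketone 16 carrying a phenylthio group on C6. Benzyne turns the sulfide into a diphenylsulfonium ylide, which adds to the C1 ketone and closes the oxirane (intramolecular Corey–Chaykovsky); the activating sulfur leaves as Ph2S.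
3. Enabling feature: in the oxirane pair C1/C6, C1 is fully substituted and carries the oxymethyl arm C7 (a latent ketone carbon), while C6 bears only H (a latent ylide carbon). The four oxygens at C2–C5 are all-trans, so all sit equatorial in the chair transition state and only one trans-diaxial betaine can close.
4. Chain synthesis: 16 ⇐ Weinreb amide 11 + PMBOCH2Li. C2–C4 come unchanged from D-glucose (thioglucoside 1); C5 is inverted through a 5,6-oxirane that thiophenolate opens at C6.
5. Ring order: the benzylidene and pyranose rings of 1 are opened in steps 2 and 6; the cyclohexane ring and the oxirane are then formed together in step 12, and no ring is closed afterwards.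

Key step: step 12

Remark: compounds 1, 12, 13 and 17 are taken as commercial; intermediates up to 16 carry carbohydrate numbering (glucose C1–C6 = target C1–C6), later ones the target numbering.

**Route**

Step 1
Reactants: 1 phenyl 4,6-O-[(R)-benzylidene]-1-thio-β-D-glucopyranoside
Product: 2 phenyl 4,6-O-[(R)-benzylidene]-2,3-bis-O-(4-methoxybenzyl)-1-thio-β-D-glucopyranoside
Conditions: NaH, PMBCl, TBAI (cat.), DMF, 0 °C → rt
Reagents that add atoms: 4-methoxybenzyl chloride, COc1ccc(CCl)cc1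
Why: Williamson etherification of the two free equatorial hydroxyls; thioglycoside and acetal are base-stable and no stereocentre is touched.

Step 2
Reactants: 2 phenyl 4,6-O-[(R)-benzylidene]-2,3-bis-O-(4-methoxybenzyl)-1-thio-β-D-glucopyranoside
Product: 3 phenyl 4-O-benzyl-2,3-bis-O-(4-methoxybenzyl)-1-thio-β-D-glucopyranoside
Conditions: BH3·THF, Cu(OTf)2 (cat.), CH2Cl2, rt; MeOH quench
Reagents that add atoms: none
Why: Lewis-acid-catalysed borane reductive opening of a 4,6-O-benzylidene acetal, which should leave the benzyl group on O4 and free the primary 6-OH while sparing PMB ethers and the thioglycoside.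

Step 3
Reactants: 3 phenyl 4-O-benzyl-2,3-bis-O-(4-methoxybenzyl)-1-thio-β-D-glucopyranoside
Product: 4 phenyl 4-O-benzyl-6-O-(tert-butyldiphenylsilyl)-2,3-bis-O-(4-methoxybenzyl)-1-thio-β-D-glucopyranoside
Conditions: TBDPSCl, imidazole, DMF, rt
Reagents that add atoms: tert-butyl(chloro)diphenylsilane, CC(C)(C)[Si](Cl)(c1ccccc1)c1ccccc1
Why: silylation of the only free (primary) hydroxyl as a fluoride-labile placeholder for the later O6 nucleophile.

Step 4
Reactants: 4 phenyl 4-O-benzyl-6-O-(tert-butyldiphenylsilyl)-2,3-bis-O-(4-methoxybenzyl)-1-thio-β-D-glucopyranoside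
Product: 5 4-O-benzyl-6-O-(tert-butyldiphenylsilyl)-2,3-bis-O-(4-methoxybenzyl)-D-glucopyranose (anomeric mixture)
Conditions: NBS, acetone/H2O (9:1), 0 °C
Reagents that add atoms: water, O
Why: NBS-promoted thioglycoside hydrolysis (bromosulfonium activation, water capture of the oxocarbenium ion) should free the anomeric centre without harming PMB, benzyl or silyl ethers; the anomeric mixture is irrelevant because C1 is oxidised next.

Step 5
Reactants: 5 4-O-benzyl-6-O-(tert-butyldiphenylsilyl)-2,3-bis-O-(4-methoxybenzyl)-D-glucopyranose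
Product: 6 4-O-benzyl-6-O-(tert-butyldiphenylsilyl)-2,3-bis-O-(4-methoxybenzyl)-D-glucono-1,5-lactone
Conditions: Ac2O, DMSO, rt
Reagents that add atoms: none
Why: Albright–Goldman (DMSO/Ac2O) oxidation of a lactol to the 1,5-lactone, the standard method for per-O-alkylated aldoses, with no base that could epimerise C2.

Step 6
Reactants: 6 4-O-benzyl-6-O-(tert-butyldiphenylsilyl)-2,3-bis-O-(4-methoxybenzyl)-D-glucono-1,5-lactone
Product: 7 N-methoxy-N-methyl-4-O-benzyl-6-O-(tert-butyldiphenylsilyl)-2,3-bis-O-(4-methoxybenzyl)-D-gluconamide (free 5-OH)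
Conditions: MeNHOMe·HCl, AlMe3, CH2Cl2, 0 °C → rt; Rochelle salt work-up; used directly
Reagents that add atoms: N,O-dimethylhydroxylamine hydrochloride, CNOC.Cl
Why: aluminium-amide aminolysis of the lactone (Weinreb amide formation) should open the pyranose ring, make C1 a mono-acylating centre and expose 5-OH as the only free hydroxyl; the D-gluco centres are untouched.

Step 7
Reactants: 7 N-methoxy-N-methyl-4-O-benzyl-6-O-(tert-butyldiphenylsilyl)-2,3-bis-O-(4-methoxybenzyl)-D-gluconamide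
Product: 8 N-methoxy-N-methyl-4-O-benzyl-6-O-(tert-butyldiphenylsilyl)-5-O-methanesulfonyl-2,3-bis-O-(4-methoxybenzyl)-D-gluconamide
Conditions: MsCl, Et3N, CH2Cl2, 0 °C
Reagents that add atoms: methanesulfonyl chloride, CS(=O)(=O)Cl
Why: sulfonylation of the lone secondary alcohol turns O5 into a leaving group for inversion at C5 and blocks relactonisation.

Step 8
Reactants: 8 N-methoxy-N-methyl-4-O-benzyl-6-O-(tert-butyldiphenylsilyl)-5-O-methanesulfonyl-2,3-bis-O-(4-methoxybenzyl)-D-gluconamide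
Product: 10 N-methoxy-N-methyl-4-O-benzyl-2,3-bis-O-(4-methoxybenzyl)-6-S-phenyl-6-thio-L-idonamide (free 5-OH), via 5,6-anhydro-L-idonamide 9 (not isolated)
Conditions: TBAF, THF, 0 °C → rt; then PhSH, Et3N (cat.), MeOH, rt
Reagents that add atoms: thiophenol, Sc1ccccc1
Why: fluoride desilylation gives the C6 alkoxide, which displaces the C5 mesylate (intramolecular Williamson, 3-exo-tet) with inversion to the L-ido oxirane; thiolate then opens it at the primary carbon (SN2), which should fix the C5 configuration of the target and place sulfur on C6.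

Step 9
Reactants: 10 N-methoxy-N-methyl-4-O-benzyl-2,3-bis-O-(4-methoxybenzyl)-6-S-phenyl-6-thio-L-idonamide
Product: 11 N-methoxy-N-methyl-4,5-di-O-benzyl-2,3-bis-O-(4-methoxybenzyl)-6-S-phenyl-6-thio-L-idonamide
Conditions: NaH, BnBr, TBAI (cat.), DMF, 0 °C
Reagents that add atoms: benzyl bromide, BrCc1ccccc1
Why: Williamson benzylation of the only free hydroxyl; the aryl alkyl sulfide is not alkylated and a short reaction at 0 °C should avoid α-epimerisation of the amide.

Step 10
Reactants: 12 tributyl(iodomethyl)stannane; 13 4-methoxybenzyl alcohol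
Product: 14 tributyl{[(4-methoxybenzyl)oxy]methyl}stannane
Conditions: NaH, THF/DMF, 0 °C → rt
Reagents that add atoms: none
Why: Williamson alkylation of the alkoxide by the iodomethylstannane gives the α-alkoxymethylstannane needed for tin–lithium exchange.

Step 11
Reactants: 11 N-methoxy-N-methyl-4,5-di-O-benzyl-2,3-bis-O-(4-methoxybenzyl)-6-S-phenyl-6-thio-L-idonamide; 14 tributyl{[(4-methoxybenzyl)oxy]methyl}stannane
Product: 16 5,6-di-O-benzyl-1,3,4-tris-O-(4-methoxybenzyl)-7-S-phenyl-7-thio-keto-L-ido-hept-2-ulose (open chain PMBOCH2–CO–[CH(OPMB)]2–[CH(OBn)]2–CH2SPh), via alkoxymethyllithium 15 (not isolated)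
Conditions: 14, n-BuLi, THF, −78 °C; then 11, −78 °C; aq. NH4Cl
Reagents that add atoms: none
Why: tin–lithium exchange gives the α-alkoxymethyllithium, which should add once to the Weinreb amide (stable chelate) and give the 1-alkoxy-2-ketone on work-up; nothing is enolised at −78 °C.

Step 12
Reactants: 16 5,6-di-O-benzyl-1,3,4-tris-O-(4-methoxybenzyl)-7-S-phenyl-7-thio-keto-L-ido-hept-2-ulose; 17 2-(trimethylsilyl)phenyl trifluoromethanesulfonate
Product: 20 4,5-bis(benzyloxy)-2,3-bis[(4-methoxybenzyl)oxy]-1-{[(4-methoxybenzyl)oxy]methyl}-7-oxabicyclo[4.1.0]heptane (configuration at C1–C6 as in the target), via sulfonium ylide 18 (not isolated), via oxido-sulfonium betaine 19 (not isolated)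
Conditions: KF, 18-crown-6, THF (0.02 M), 17 (2.5 equiv) added slowly, 0 °C → rt
Reagents that add atoms: none
Why: Proposed new method: fluoride releases benzyne from 17, the C6 thioether of 16 (the only soft nucleophile) adds to it, and the ortho-sulfonio aryl anion takes a proton from C6, the only sp3 carbon on sulfur, so the alkyl(diphenyl)sulfonium ylide 18 should form regiospecifically without added base; the ylide carbon then adds to the C1 ketone and the alkoxide of betaine 19 displaces diphenyl sulfide, i.e. an intramolecular Corey–Chaykovsky epoxidation. The closest known reaction types are ylide generation by S-arylation of thioethers with arynes, epoxidation of ketones by alkyl(diphenyl)sulfonium ylides, and sulfonium-ylide epoxy-annulations that give cis-fused bicyclic epoxides from tethered ketones; new here is the all-carbon six-membered closure on a polyoxygenated chain. The cyclohexane ring closes by 6-exo-trig attack of C6 on the C1 carbonyl (C1–C6 bond) and the oxirane by 3-exo-tet attack of O1 on C6 with loss of Ph2S. C1 and C6 are controlled by the chair transition state: the four ether groups at C2–C5 (all-trans, L-ido) are equatorial and the bulkier C7 arm of the ketone is equatorial, so the carbonyl oxygen is axial, and only the betaine with the sulfonium group axial and anti to O1 can close, which puts the oxirane oxygen cis to O2 and trans to O5 as in the target. The step needs S- over O-arylation, ylide formation only at C6, and addition faster than enolisation or β-alkoxide loss; these should be secured by the higher aryne affinity of sulfur, by the two phenyl groups on sulfur, and by the neutral medium together with the intramolecular six-membered closure at high dilution.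

Step 13
Reactants: 20 4,5-bis(benzyloxy)-2,3-bis[(4-methoxybenzyl)oxy]-1-{[(4-methoxybenzyl)oxy]methyl}-7-oxabicyclo[4.1.0]heptane
Product: 21 [4,5-bis(benzyloxy)-2,3-dihydroxy-7-oxabicyclo[4.1.0]heptan-1-yl]methanol (target configuration)
Conditions: DDQ, CH2Cl2/pH 7 phosphate buffer (10:1), 0 °C → rt
Reagents that add atoms: none
Why: oxidative PMB cleavage by DDQ (benzylic hydride abstraction, then hydrolysis) in buffered wet solvent should remove the three PMB ethers while sparing benzyl ethers and the oxirane; water suppresses p-methoxybenzylidene acetal formation.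

Step 14
Reactants: 21 [4,5-bis(benzyloxy)-2,3-dihydroxy-7-oxabicyclo[4.1.0]heptan-1-yl]methanol
Product: 23 [2,3-diacetoxy-4,5-bis(benzyloxy)-7-oxabicyclo[4.1.0]heptan-1-yl]methyl benzoate (target configuration), via 7-O-benzoyl diol 22 (not isolated)
Conditions: BzCl (1.05 equiv), 2,4,6-collidine, CH2Cl2, −40 °C; then Ac2O, DMAP, pyridine, 0 °C → rt
Reagents that add atoms: benzoyl chloride, O=C(Cl)c1ccccc1; acetic anhydride, CC(=O)OC(C)=O
Why: kinetically selective acylation, the primary C7 hydroxyl being benzoylated first at low temperature before exhaustive DMAP-catalysed acetylation of the two secondary hydroxyls (nucleophilic acyl substitution); no stereocentre is involved.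

Step 15
Reactants: 23 [2,3-diacetoxy-4,5-bis(benzyloxy)-7-oxabicyclo[4.1.0]heptan-1-yl]methyl benzoate
Product: 24 [(1S,2R,3S,4R,5R,6S)-2,3-diacetoxy-4,5-dihydroxy-7-oxabicyclo[4.1.0]heptan-1-yl]methyl benzoate (CNP0171674.1)
Conditions: H2 (1 atm), 10% Pd/C, EtOAc, rt
Reagents that add atoms: none
Why: palladium-catalysed hydrogenolysis of the two benzyl ethers under neutral aprotic conditions should spare the esters and the non-benzylic oxirane and avoid base-induced acyl migration.

**Compound list**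

1 | phenyl 4,6-O-[(R)-benzylidene]-1-thio-β-D-glucopyranoside | c1ccccc1S[C@H]1[C@H](O)[C@@H](O)[C@@H]2O[C@H](c3ccccc3)OC[C@H]2O1 | starting material
2 | phenyl 4,6-O-[(R)-benzylidene]-2,3-bis-O-(4-methoxybenzyl)-1-thio-β-D-glucopyranoside | c1ccccc1S[C@H]1[C@H](OCc2ccc(OC)cc2)[C@@H](OCc2ccc(OC)cc2)[C@@H]2O[C@H](c3ccccc3)OC[C@H]2O1 | intermediate
3 | phenyl 4-O-benzyl-2,3-bis-O-(4-methoxybenzyl)-1-thio-β-D-glucopyranoside | c1ccccc1S[C@H]1[C@H](OCc2ccc(OC)cc2)[C@@H](OCc2ccc(OC)cc2)[C@H](OCc2ccccc2)[C@@H](CO)O1 | intermediate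
4 | phenyl 4-O-benzyl-6-O-(tert-butyldiphenylsilyl)-2,3-bis-O-(4-methoxybenzyl)-1-thio-β-D-glucopyranoside | c1ccccc1S[C@H]1[C@H](OCc2ccc(OC)cc2)[C@@H](OCc2ccc(OC)cc2)[C@H](OCc2ccccc2)[C@@H](CO[Si](c2ccccc2)(c2ccccc2)C(C)(C)C)O1 | intermediate
5 | 4-O-benzyl-6-O-(tert-butyldiphenylsilyl)-2,3-bis-O-(4-methoxybenzyl)-D-glucopyranose (anomeric mixture) | OC1[C@H](OCc2ccc(OC)cc2)[C@@H](OCc2ccc(OC)cc2)[C@H](OCc2ccccc2)[C@@H](CO[Si](c2ccccc2)(c2ccccc2)C(C)(C)C)O1 | intermediate
6 | 4-O-benzyl-6-O-(tert-butyldiphenylsilyl)-2,3-bis-O-(4-methoxybenzyl)-D-glucono-1,5-lactone | O=C1[C@H](OCc2ccc(OC)cc2)[C@@H](OCc2ccc(OC)cc2)[C@H](OCc2ccccc2)[C@@H](CO[Si](c2ccccc2)(c2ccccc2)C(C)(C)C)O1 | intermediate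
7 | N-methoxy-N-methyl-4-O-benzyl-6-O-(tert-butyldiphenylsilyl)-2,3-bis-O-(4-methoxybenzyl)-D-gluconamide | CON(C)C(=O)[C@H](OCc1ccc(OC)cc1)[C@@H](OCc1ccc(OC)cc1)[C@H](OCc1ccccc1)[C@@H](CO[Si](c1ccccc1)(c1ccccc1)C(C)(C)C)O | intermediate
8 | 5-O-methanesulfonate of 7 | CON(C)C(=O)[C@H](OCc1ccc(OC)cc1)[C@@H](OCc1ccc(OC)cc1)[C@H](OCc1ccccc1)[C@@H](CO[Si](c1ccccc1)(c1ccccc1)C(C)(C)C)OS(C)(=O)=O | intermediate
9 | N-methoxy-N-methyl-5,6-anhydro-4-O-benzyl-2,3-bis-O-(4-methoxybenzyl)-L-idonamide | CON(C)C(=O)[C@H](OCc1ccc(OC)cc1)[C@@H](OCc1ccc(OC)cc1)[C@H](OCc1ccccc1)[C@@H]1CO1 | intermediate (not isolated)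
10 | N-methoxy-N-methyl-4-O-benzyl-2,3-bis-O-(4-methoxybenzyl)-6-S-phenyl-6-thio-L-idonamide | CON(C)C(=O)[C@H](OCc1ccc(OC)cc1)[C@@H](OCc1ccc(OC)cc1)[C@H](OCc1ccccc1)[C@H](CSc1ccccc1)O | intermediate
11 | N-methoxy-N-methyl-4,5-di-O-benzyl-2,3-bis-O-(4-methoxybenzyl)-6-S-phenyl-6-thio-L-idonamide | CON(C)C(=O)[C@H](OCc1ccc(OC)cc1)[C@@H](OCc1ccc(OC)cc1)[C@H](OCc1ccccc1)[C@H](CSc1ccccc1)OCc1ccccc1 | intermediate
12 | tributyl(iodomethyl)stannane | CCCC[Sn](CCCC)(CCCC)CI | starting material
13 | 4-methoxybenzyl alcohol | COc1ccc(CO)cc1 | starting material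
14 | tributyl{[(4-methoxybenzyl)oxy]methyl}stannane | CCCC[Sn](CCCC)(CCCC)COCc1ccc(OC)cc1 | intermediate
15 | [(4-methoxybenzyl)oxy]methyllithium | [Li]COCc1ccc(OC)cc1 | intermediate (not isolated)
16 | 5,6-di-O-benzyl-1,3,4-tris-O-(4-methoxybenzyl)-7-S-phenyl-7-thio-keto-L-ido-hept-2-ulose | COc1ccc(COCC(=O)[C@H](OCc2ccc(OC)cc2)[C@@H](OCc2ccc(OC)cc2)[C@H](OCc2ccccc2)[C@H](CSc2ccccc2)OCc2ccccc2)cc1 | intermediate
17 | 2-(trimethylsilyl)phenyl trifluoromethanesulfonate | C[Si](C)(C)c1ccccc1OS(=O)(=O)C(F)(F)F | starting material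
18 | diphenylsulfonium ylide of 16 (carbanion at C6) | COc1ccc(COCC(=O)[C@H](OCc2ccc(OC)cc2)[C@@H](OCc2ccc(OC)cc2)[C@H](OCc2ccccc2)[C@H]([CH-][S+](c2ccccc2)c2ccccc2)OCc2ccccc2)cc1 | intermediate (not isolated)
19 | cyclohexane betaine, C1 axial alkoxide anti to C6 axial diphenylsulfonio group | COc1ccc(CO[C@H]2[C@H](OCc3ccccc3)[C@@H](OCc3ccccc3)[C@@H]([S+](c3ccccc3)c3ccccc3)[C@@]([O-])(COCc3ccc(OC)cc3)[C@@H]2OCc2ccc(OC)cc2)cc1 | intermediate (not isolated)
20 | 4,5-bis(benzyloxy)-2,3-bis[(4-methoxybenzyl)oxy]-1-{[(4-methoxybenzyl)oxy]methyl}-7-oxabicyclo[4.1.0]heptane | COc1ccc(CO[C@H]2[C@H](OCc3ccccc3)[C@@H](OCc3ccccc3)[C@@H]3O[C@]3(COCc3ccc(OC)cc3)[C@@H]2OCc2ccc(OC)cc2)cc1 | intermediate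
21 | [4,5-bis(benzyloxy)-2,3-dihydroxy-7-oxabicyclo[4.1.0]heptan-1-yl]methanol | O[C@H]1[C@H](OCc2ccccc2)[C@@H](OCc2ccccc2)[C@@H]2O[C@]2(CO)[C@@H]1O | intermediate
22 | [4,5-bis(benzyloxy)-2,3-dihydroxy-7-oxabicyclo[4.1.0]heptan-1-yl]methyl benzoate | O[C@H]1[C@H](OCc2ccccc2)[C@@H](OCc2ccccc2)[C@@H]2O[C@]2(COC(=O)c2ccccc2)[C@@H]1O | intermediate (not isolated)
23 | [2,3-diacetoxy-4,5-bis(benzyloxy)-7-oxabicyclo[4.1.0]heptan-1-yl]methyl benzoate | CC(=O)O[C@H]1[C@H](OCc2ccccc2)[C@@H](OCc2ccccc2)[C@@H]2O[C@]2(COC(=O)c2ccccc2)[C@@H]1OC(C)=O | intermediate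
24 | [(1S,2R,3S,4R,5R,6S)-2,3-diacetoxy-4,5-dihydroxy-7-oxabicyclo[4.1.0]heptan-1-yl]methyl benzoate | CC(=O)O[C@H]1[C@H](O)[C@@H](O)[C@@H]2O[C@]2(COC(=O)c2ccccc2)[C@@H]1OC(C)=O | target

**Step count and risks**

Total step count: 15. Longest linear sequence: 14 steps (steps 1–9 and 11–15, from 1 to 24); step 10 is a one-step side branch.

Steps most likely to fail:

1. Step 12 (proposed new method). What may go wrong: carbonyl addition through a gauche betaine that cannot collapse to the oxirane and decays by 1,2-shift or elimination; competing O-arylation or capture of benzyne by the liberated diphenyl sulfide; ylide-mediated enolisation with β-alkoxide loss. Fallback with known chemistry, setting out from 16 and returning at 21, with the carbocycle closed by olefin metathesis and the oxirane made afterwards: the sulfide is oxidised (NaIO4, MeOH/H2O) to the sulfoxide F1. Pummerer rearrangement (TFAA, 2,6-lutidine, then aq. NaHCO3) gives the keto-aldehyde F2. Double Wittig methylenation (Ph3P=CH2, THF, −78 → 0 °C) gives the 1,7-diene F3. Ring-closing metathesis (Grubbs second-generation catalyst, CH2Cl2, 40 °C) closes the C1=C6 cyclohexene F4. DDQ removes the PMB ethers to give the allylic triol F5. Hydroxyl-directed epoxidation (mCPBA, CH2Cl2, 0 °C; syn to the free allylic C2–OH and anti to the C5 benzyl ether) gives 21.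

2. Step 14. What may go wrong: loss of site control in the benzoylation (acylation of the C2/C3 secondary hydroxyls, or benzoyl migration before acetylation), giving scrambled ester patterns. Fallback setting out from 21 and returning at 23, replacing kinetic benzoylation by a temporary bulky silyl group: primary-selective silylation (TBDPSCl, imidazole, DMF) gives the silyl ether F6. Acetylation (Ac2O, DMAP, pyridine) gives the diacetate F7. Buffered desilylation (HF·pyridine, pyridine, THF, 0 °C) gives the primary alcohol F8, and benzoylation (BzCl, pyridine) gives 23.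

3. Step 8. What may go wrong: thiolate displacement or elimination at the secondary mesylate before the oxirane has closed, or relactonisation of the hydroxy amide, which would erode the C5 inversion. Fallback setting out from 7 and returning at 10, separating inversion from sulfur introduction: Mitsunobu inversion (4-nitrobenzoic acid, PPh3, DIAD, toluene) gives the inverted ester F9. Methanolysis and desilylation (K2CO3, MeOH; then TBAF, THF) give the L-ido 5,6-diol F10. Primary-selective phosphine/disulfide thioetherification (PhSSPh, Bu3P, pyridine) gives 10.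

**Further compounds**

F1 | step 12 | sulfoxide of 16 (S-oxide at the C6 phenylthio group) | COc1ccc(COCC(=O)[C@H](OCc2ccc(OC)cc2)[C@@H](OCc2ccc(OC)cc2)[C@H](OCc2ccccc2)[C@H](CS(=O)c2ccccc2)OCc2ccccc2)cc1
F2 | step 12 | keto-aldehyde (C1 ketone, C6 aldehyde) | COc1ccc(COCC(=O)[C@H](OCc2ccc(OC)cc2)[C@@H](OCc2ccc(OC)cc2)[C@H](OCc2ccccc2)[C@H](C=O)OCc2ccccc2)cc1
F3 | step 12 | 1,7-diene (C1 methylidene, C5 vinyl) | COc1ccc(COCC(=C)[C@H](OCc2ccc(OC)cc2)[C@@H](OCc2ccc(OC)cc2)[C@H](OCc2ccccc2)[C@H](C=C)OCc2ccccc2)cc1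
F4 | step 12 | C1=C6 cyclohexene, 4,5-di-O-benzyl-2,3,7-tris-O-(4-methoxybenzyl) | COc1ccc(CO[C@H]2[C@H](OCc3ccccc3)[C@@H](OCc3ccccc3)C=C(COCc3ccc(OC)cc3)[C@@H]2OCc2ccc(OC)cc2)cc1
F5 | step 12 | 4,5-bis(benzyloxy)-1-(hydroxymethyl)cyclohex-1(6)-ene-2,3-diol | O[C@H]1[C@H](OCc2ccccc2)[C@@H](OCc2ccccc2)C=C(CO)[C@@H]1O
F6 | step 14 | 7-O-(tert-butyldiphenylsilyl) ether of 21 | O[C@H]1[C@H](OCc2ccccc2)[C@@H](OCc2ccccc2)[C@@H]2O[C@]2(CO[Si](c2ccccc2)(c2ccccc2)C(C)(C)C)[C@@H]1O
F7 | step 14 | 2,3-di-O-acetyl-7-O-(tert-butyldiphenylsilyl) derivative | CC(=O)O[C@H]1[C@H](OCc2ccccc2)[C@@H](OCc2ccccc2)[C@@H]2O[C@]2(CO[Si](c2ccccc2)(c2ccccc2)C(C)(C)C)[C@@H]1OC(C)=O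
F8 | step 14 | 2,3-di-O-acetyl-4,5-di-O-benzyl epoxy alcohol (free C7–OH) | CC(=O)O[C@H]1[C@H](OCc2ccccc2)[C@@H](OCc2ccccc2)[C@@H]2O[C@]2(CO)[C@@H]1OC(C)=O
F9 | step 8 | 5-O-(4-nitrobenzoyl)-6-O-(tert-butyldiphenylsilyl)-L-idonamide (C5 inverted) | CON(C)C(=O)[C@H](OCc1ccc(OC)cc1)[C@@H](OCc1ccc(OC)cc1)[C@H](OCc1ccccc1)[C@H](CO[Si](c1ccccc1)(c1ccccc1)C(C)(C)C)OC(=O)c1ccc(cc1)[N+](=O)[O-]
F10 | step 8 | N-methoxy-N-methyl-4-O-benzyl-2,3-bis-O-(4-methoxybenzyl)-L-idonamide (5,6-diol) | CON(C)C(=O)[C@H](OCc1ccc(OC)cc1)[C@@H](OCc1ccc(OC)cc1)[C@H](OCc1ccccc1)[C@H](CO)O
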